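## Retrosynthetic overview
1. Cut both quinone-O–acyl ester C–O bonds (made last, in one operation). This gives atromentin plus two equivalents of potassium (2Z,4S,5S)-4,5-epoxyhex-2-enoate.
2. The epoxy carboxylate comes from its methyl ester, made by Z-selective olefination of (2R,3S)-2,3-epoxybutanal. The aldehyde traces back to Sharpless epoxidation of crotyl alcohol, whose C–O bonds set all four stereocentres.
3. Atromentin comes from C–Cl to C–OH exchange on 2,5-dichloro-3,6-bis(4-hydroxyphenyl)benzoquinone, itself made by double radical arylation of 2,5-dichlorobenzoquinone with diazotised 4-aminophenol.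
4. Ring order: the oxirane is the only ring that is made (first step of the side-chain branch). The quinone ring and both phenol rings are bought intact.

Assumption: commercial crotyl alcohol is taken as the E isomer (about 95% E). The few per cent of cis-epoxide it gives are removed by chromatography at the methyl ester stage.

## Route

Step 1
Reactants: 1 (E)-but-2-en-1-ol (crotyl alcohol)
Product: 2 [(2S,3S)-3-methyloxiran-2-yl]methanol
Conditions: Ti(OiPr)4 (5 mol %), L-(+)-diisopropyl tartrate (6 mol %), t-BuOOH (1.5 equiv, decane), 4 Å sieves, CH2Cl2, −20 °C; non-aqueous work-up, distillation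
Reagents that add atoms: tert-butyl hydroperoxide, CC(C)(C)OO
Why: Sharpless asymmetric epoxidation, in which the titanium L-(+)-tartrate complex delivers oxygen to the face of the bound allylic alcohol that gives the (2S,3S) epoxy alcohol (typically 90–95% ee), and the E alkene is transferred stereospecifically into the trans oxirane, so both stereocentres of each side chain are set here.

Step 2
Reactants: 2 [(2S,3S)-3-methyloxiran-2-yl]methanol; 3 methyl 2-[bis(2,2,2-trifluoroethoxy)phosphoryl]acetate
Product: 5 methyl (2Z)-3-[(2S,3S)-3-methyloxiran-2-yl]prop-2-enoate, via epoxy aldehyde 4 (not isolated)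
Conditions: 2-iodoxybenzoic acid (1.5 equiv), EtOAc, 75 °C; cool, MgSO4, filter; filtrate added to 3 (1.15 equiv), KN(SiMe3)2 (1.1 equiv), 18-crown-6 (3 equiv), THF, −78 °C
Reagents that add atoms: phosphonate 3, COC(=O)CP(=O)(OCC(F)(F)F)OCC(F)(F)F (gives C1, C2 and the OMe group)
Why: The heterogeneous 2-iodoxybenzoic acid oxidation needs only a filtration, so the volatile, water-soluble aldehyde (2R,3S)-3-methyloxirane-2-carbaldehyde is never handled neat and its oxirane centres are untouched, and the Still–Gennari variant of the Horner–Wadsworth–Emmons reaction gives the Z enoate (usually above 10:1) because the electron-poor phosphonate with crown-separated potassium eliminates fast and irreversibly from the kinetic adduct; no new stereocentre is formed.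

Step 3
Reactants: 5 methyl (2Z)-3-[(2S,3S)-3-methyloxiran-2-yl]prop-2-enoate
Product: 6 potassium (2Z)-3-[(2S,3S)-3-methyloxiran-2-yl]prop-2-enoate
Conditions: KOSiMe3 (0.98 equiv), Et2O, 0 °C to rt; salt filtered under N2, washed with Et2O, dried in vacuo
Reagents that add atoms: potassium trimethylsilanolate, C[Si](C)(C)[O-].[K+]
Why: Anhydrous silanolate ester cleavage gives the carboxylate, which precipitates from ether and is thereby protected from further attack, and because the acid is never protonated it cannot cyclise to osmundalactone; the Z alkene and both stereocentres are untouched.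

Step 4
Reactants: 7 2,5-dichloro-1,4-benzoquinone; 8 4-aminophenol
Product: 10 2,5-dichloro-3,6-bis(4-hydroxyphenyl)-1,4-benzoquinone, via diazonium chloride 9 (not isolated)
Conditions: 8 (2.6 equiv), NaNO2, aq HCl, 0 °C; then 7 (1.0 equiv), NaOAc, H2O/acetone, 5 °C to rt; product filtered off and washed
Reagents that add atoms: sodium nitrite, [Na+].[O-]N=O, and hydrogen chloride, Cl (both only into intermediate 9; none of their atoms stays in 10)
Why: Meerwein-type radical chain arylation of a quinone, in which the nucleophilic 4-hydroxyphenyl radical from 9 adds to the electron-poor quinone and the adduct is re-oxidised by further diazonium ion; C3 and C6 are the only free positions of 7, so the regiochemistry is unambiguous and no stereocentre is involved.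

Step 5
Reactants: 10 2,5-dichloro-3,6-bis(4-hydroxyphenyl)-1,4-benzoquinone
Product: 12 atromentin (2,5-dihydroxy-3,6-bis(4-hydroxyphenyl)-1,4-benzoquinone), via tetrasodium salt 11 (not isolated)
Conditions: 2 M aq NaOH, 1,4-dioxane, 80 °C, N2; filter; then 2 M HCl, 0 °C; solid collected, recrystallised from AcOH, dried
Reagents that add atoms: sodium hydroxide, [Na+].[OH-]
Why: Addition–elimination of hydroxide on the two vinylogous acyl chloride carbons (classical chloroquinone hydrolysis) is driven by formation of the delocalised quinone-olate, and the base-soluble, acid-insoluble product purifies itself in the work-up.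

Step 6
Reactants: 6 potassium (2Z)-3-[(2S,3S)-3-methyloxiran-2-yl]prop-2-enoate (2.1 equiv); 12 atromentin (1.0 equiv); 13 1-chloro-N,N,2-trimethylprop-1-en-1-amine (2.1 equiv)
Product: 15 target CNP0407724.1 = atromentin 2,5-bis[(2Z,4S,5S)-4,5-epoxyhex-2-enoate], via acyloxyenamine 14 (not isolated)
Conditions: 6, 13, THF, −20 to 0 °C, 1 h, KCl filtered off under N2; filtrate added to 12, THF, −20 to 0 °C, 2 h; pH 5 citrate buffer; chromatography on acid-washed silica without alcohols
Reagents that add atoms: 1-chloro-N,N,2-trimethylprop-1-en-1-amine 13, CC(C)=C(Cl)N(C)C (only into intermediate 14; none of its atoms stays in 15)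
Why: Proposed new method: proton-gated double O-acylation of a hydroxyquinone. Carboxylate 6 adds to the keteniminium chloride form of 13, and insoluble KCl leaves, so the neutral ketene O,N-acetal 14 forms with no proton and no soluble chloride and cannot turn into an acid chloride. Compound 14 is inert until it is protonated on carbon, and in 12 only the two vinylogous-acid quinone OH groups (pKa about 3–4) do this quickly, whereas the phenols (pKa about 10) are slower by several orders of magnitude. Each protonation creates an acyloxyiminium/quinone-olate contact ion pair that collapses by C–O bond formation at the acyl carbon and releases an inert amide, and that strongly exergonic amide formation pays for the high-energy vinylogous anhydride and makes the step irreversible. No base, free carboxylate or nucleophilic catalyst is ever present, so de-acylation of the product, acyl migration to the phenols, Z-to-E isomerisation, lactonisation and epoxide opening have no promoter, and the four stereocentres are carried in unchanged from 6. The closest known reaction types are anhydride and amide formation through ynamine- or ynamide-derived α-acyloxyenamines and acid chloride formation with α-chloroenamines; neither the salt entry to 14 nor acyl transfer to a hydroxyquinone beside free phenols has been shown.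

## Compound list
1 | (E)-but-2-en-1-ol | C/C=C/CO | starting material
2 | [(2S,3S)-3-methyloxiran-2-yl]methanol | C[C@@H]1O[C@H]1CO | intermediate
3 | methyl 2-[bis(2,2,2-trifluoroethoxy)phosphoryl]acetate | COC(=O)CP(=O)(OCC(F)(F)F)OCC(F)(F)F | starting material
4 | (2R,3S)-3-methyloxirane-2-carbaldehyde | C[C@@H]1O[C@H]1C=O | intermediate
5 | methyl (2Z)-3-[(2S,3S)-3-methyloxiran-2-yl]prop-2-enoate | C[C@@H]1O[C@H]1/C=C\C(=O)OC | intermediate
6 | potassium (2Z)-3-[(2S,3S)-3-methyloxiran-2-yl]prop-2-enoate | C[C@@H]1O[C@H]1/C=C\C(=O)[O-].[K+] | intermediate
7 | 2,5-dichloro-1,4-benzoquinone | O=C1C=C(Cl)C(=O)C=C1Cl | starting material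
8 | 4-aminophenol | Nc1ccc(O)cc1 | starting material
9 | 4-hydroxybenzenediazonium chloride | Oc1ccc(cc1)[N+]#N.[Cl-] | intermediate
10 | 2,5-dichloro-3,6-bis(4-hydroxyphenyl)-1,4-benzoquinone | O=C1C(Cl)=C(c2ccc(O)cc2)C(=O)C(Cl)=C1c1ccc(O)cc1 | intermediate
11 | atromentin tetrasodium salt | [Na+].[Na+].[Na+].[Na+].[O-]c1ccc(cc1)C1=C([O-])C(=O)C(c2ccc([O-])cc2)=C([O-])C1=O | intermediate
12 | atromentin, 2,5-dihydroxy-3,6-bis(4-hydroxyphenyl)-1,4-benzoquinone | O=C1C(O)=C(c2ccc(O)cc2)C(=O)C(O)=C1c1ccc(O)cc1 | intermediate
13 | 1-chloro-N,N,2-trimethylprop-1-en-1-amine | CC(C)=C(Cl)N(C)C | starting material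
14 | 1-(dimethylamino)-2-methylprop-1-en-1-yl (2Z)-3-[(2S,3S)-3-methyloxiran-2-yl]prop-2-enoate | C[C@@H]1O[C@H]1/C=C\C(=O)OC(N(C)C)=C(C)C | intermediate
15 | 2,5-bis(4-hydroxyphenyl)-3,6-dioxocyclohexa-1,4-diene-1,4-diyl bis{(2Z)-3-[(2S,3S)-3-methyloxiran-2-yl]prop-2-enoate} | C[C@@H]1O[C@H]1/C=C\C(=O)OC1=C(c2ccc(O)cc2)C(=O)C(OC(=O)/C=C\[C@@H]2O[C@H]2C)=C(c2ccc(O)cc2)C1=O | target

## Step count and risks
Total steps: 6. Longest linear sequence: 4 (steps 1, 2, 3, 6). The quinone branch is steps 4, 5, 6.

Enantiopurity: two molecules of 6 end up in one molecule of 15. About 94% ee in 2 therefore becomes above 99.5% ee in 15, together with about 6% of the meso (4S,5S,4'R,5'R) diastereomer. That diastereomer is removed by crystallisation or preparative HPLC.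

**Most likely to fail, first: step 6, the proposed new step.**
- The heterogeneous salt metathesis may be slow.
- Intermediate 14 may undergo an O-to-C acyl shift, or its oxirane oxygen may attack the activated acyl group.
- A little phenol acylation or loss of the labile esters on silica is possible.

The fallback uses only known chemistry. It sets out from 12 and 6 and comes back at 15.
- Treat 12 with TBSCl (2.2 equiv) and imidazole in DMF. Any silyl group that lands on the acidic quinone oxygens is lost again in the aqueous citric acid work-up, which gives 4,4''-bis-O-(tert-butyldimethylsilyl)atromentin F1.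
- Convert 6 with isobutyl chloroformate in THF at −20 °C into isobutyl carbonic (2Z,4S,5S)-4,5-epoxyhex-2-enoic anhydride F2.
- Acylate F1 with F2 and a catalytic amount of N-methylmorpholine. This is a classical mixed-anhydride esterification, made irreversible by loss of CO2, and it gives the bis(tert-butyldimethylsilyl) ether of the target F3.
- Cleave the two aryl silyl ethers with Et3N·3HF in THF at 0 °C to reach 15.

**Second: step 4.**
- At acetate pH the diazonium ion 9 is partly deprotonated to the sluggish diazo-oxide.
- The double arylation may stop at the mono-aryl stage or give tars.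

The fallback replaces radical C–H arylation by cross-coupling. It sets out from 7 and comes back at 10.
- Brominate the two C–H positions of 7 (Br2, AcOH, 60 °C) to get 2,5-dibromo-3,6-dichloro-1,4-benzoquinone F4.
- Run a bromide-selective double Suzuki–Miyaura coupling with commercial 4-hydroxyphenylboronic acid (Pd(PPh3)4, K2CO3, dioxane/H2O, 80 °C). This gives 10.

**Third: step 2.**
- Aldehyde 4 is small, volatile and hydrophilic.
- Losses or residual water in the filtrate would erode both yield and Z selectivity.

The fallback forms the alkene first and the oxirane second. It sets out from 3, comes back at 5, and makes steps 1 and 2 unnecessary.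
- Run the same Still–Gennari olefination of 3 on commercial (E)-crotonaldehyde to get methyl (2Z,4E)-hexa-2,4-dienoate F5.
- Epoxidise the electron-richer, ester-remote 4,5-alkene with the dioxirane generated from 1,2:4,5-di-O-isopropylidene-β-L-erythro-2,3-hexodiulo-2,6-pyranose and KHSO5 (as 2KHSO5·KHSO4·K2SO4) in MeCN/dimethoxymethane/aqueous K2CO3 buffer at 0 °C. This ketone is the enantiomer of the fructose-derived epoxidation ketone, and that enantiomer gives the (4S,5S) epoxide.

## Further compounds
F1 | step 6 | 4,4''-bis-O-(tert-butyldimethylsilyl)atromentin | CC(C)(C)[Si](C)(C)Oc1ccc(cc1)C1=C(O)C(=O)C(c2ccc(O[Si](C)(C)C(C)(C)C)cc2)=C(O)C1=O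
F2 | step 6 | isobutyl carbonic (2Z,4S,5S)-4,5-epoxyhex-2-enoic anhydride | C[C@@H]1O[C@H]1/C=C\C(=O)OC(=O)OCC(C)C
F3 | step 6 | bis(tert-butyldimethylsilyl) ether of the target | C[C@@H]1O[C@H]1/C=C\C(=O)OC1=C(c2ccc(O[Si](C)(C)C(C)(C)C)cc2)C(=O)C(OC(=O)/C=C\[C@@H]2O[C@H]2C)=C(c2ccc(O[Si](C)(C)C(C)(C)C)cc2)C1=O
F4 | step 4 | 2,5-dibromo-3,6-dichloro-1,4-benzoquinone | O=C1C(Cl)=C(Br)C(=O)C(Cl)=C1Br
F5 | step 2 | methyl (2Z,4E)-hexa-2,4-dienoate | C/C=C/C=C\C(=O)OC
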